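- I had no rate constants, but I needed only their ratio: if both substrates take the same partner and free catalyst, that ratio holds however the feed runs, and, as long as no exchange turns one substrate into the other, the drift in composition follows from it.

in all of them: left-handed substrate 0.97 M; right-handed substrate 0.97 M; partner 2.42 M (fed, over 50 min)

| charge | free catalyst | precatalyst | remark | time |
|---|---|---|---|---|
| gamma | 3.9 mM | 0.55 mM | run made earlier; the fed solution adds 0.20 times the starting volume |  |
| alpha | 3.9 mM | 1.2 mM | run made earlier; the fed solution adds 0.20 times the starting volume |  |
| beta | 1.9 mM | 0.82 mM | run made earlier; the fed solution adds 0.20 times the starting volume |  |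
| flask | 3.9 mM | 0.82 mM | the fed solution adds 0.20 times the starting volume | 50 min |

| run | time / min | left-handed product / % | right-handed product / % |
|---|---|---|---|
| gamma | 8.00 | 4 | 1 |
| gamma | 15.0 | 11 | 2 |
| gamma | 25.0 | 21 | 10 |
| gamma | 30.0 | 28 | 12 |
| gamma | 40.0 | 35 | 16 |
| gamma | 50.0 | 42 | 23 |
| alpha | 3.00 | 4 | 3 |
| alpha | 10.0 | 5 | 0 |
| alpha | 20.0 | 18 | 7 |
| alpha | 25.0 | 23 | 6 |
| alpha | 40.0 | 35 | 19 |
| alpha | 50.0 | 44 | 26 |
| beta | 4.00 | 1 | 0 |
| beta | 8.00 | 2 | 1 |
| beta | 15.0 | 5 | 1 |
| beta | 25.0 | 14 | 5 |
| beta | 50.0 | 36 | 18 |

(readings scatter by 1.5 percentage points)

* left-handed product and right-handed product together, in percent of the left-handed substrate and right-handed substrate charged together, at 50 min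
* excess of left-handed product over right-handed product in the product at 50 min
* whether the exchange between left-handed substrate and right-handed substrate keeps pace with the reaction: how far the product's excess at 50 min gets from its value without exchange to its value with instant exchange (above 80% keeps pace, below 20% hardly takes part, else lags behind)

- free catalyst is single-handed; left-handed substrate and right-handed substrate are mirror images of each other, charged as a racemate, each of them at the stated concentration
- every charge counts on the volume at the start, and the solution that is fed holds the whole dose
- an excess is below zero if the other one leads

- Let a and b be the fractions of left-handed and right-handed substrate not turned into product, so a = 1 − 2P and b = 1 − 2Q, with P and Q the product readings taken as fractions of both substrates together. At 50.0 min, ln a / ln b read 2.97 in gamma, 2.89 in alpha and 2.85 in beta. I took the mean, the selectivity factor s = 2.91, as a reading.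
- For the total I averaged gamma and alpha: 67.5%. But they differ by 5 percentage points. Was that precatalyst? That difference holds 4 readings, so its scatter is 3 points, and the flask's precatalyst lies between theirs anyway, so I kept the mean.
- That total requires a + b = 0.650, with a = b^s. I started at b = 0.5, which gave a = 0.134. Putting that back gave b = 0.516, and going round again gave 0.503. The rounds swung about the answer, so I took their middle, 0.510, and my excess came to 27.4%.
- Doubt: this assumes no exchange. Instant exchange would hold the excess at (s − 1)/(s + 1) = 48.8%, and the 20% mark of that way lies at 31.7%. Gamma gave 29.2% and alpha, with twice the precatalyst, gave less, 25.7%. Each reading carries 1.5 points, so this is a judgement: exchange hardly takes part.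
- The forecast said 67%, 28% and hardly takes part, on the ground that more precatalyst “does not raise the excess, so exchange is negligible”.
- The flask gave 65.3% and 29.0%; the exchange hardly takes part, getting 6.6% of the way.

    partner + free catalyst + left-handed substrate → free catalyst + left-handed product (k = 19.0 /M²/min)
    partner + free catalyst + right-handed substrate → free catalyst + right-handed product (k = 6.80 /M²/min)
    left-handed substrate + racemization catalyst ⇌ right-handed substrate + racemization catalyst, rate k3*[racemization catalyst]*[left-handed substrate] forward; the back reaction follows from the equilibrium constant (k = 16.0 /M/min)
    racemization catalyst → spent catalyst (k = 0.0950 /min)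
    partner + precatalyst → racemization catalyst + spent reagent (k = 0.0890 /M/min)

- In this flask at 50.0 min, left-handed substrate went to left-handed product 39 times faster than it left by the forward exchange step alone. With the read s, this flask's right-handed product of 23.2% gives left-handed product 41.9%, and the flask holds 42.1%. In the neighbour flask charged with 0.0066 M of free catalyst, right-handed product of 28.3% gives 45.6%, and that flask holds 46.1%.

The earlier runs and the new flask are simulated on assumed constants, and the scatter is random.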